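The midnight run held more substrate than the noon run, and the summer run more reagent. Yet the last readings put the share of target in the two products at 19.5% in the noon run, 19.3% in the midnight run and 18.5% in the summer run.

| flask | substrate | reagent | catalyst | remark | time |
|---|---|---|---|---|---|
| noon | 7.4 mM | 27.5 mM | 63 µM | run made earlier |  |
| midnight | 16 mM | 27.5 mM | 63 µM | run made earlier |  |
| summer | 11 mM | 41 mM | 63 µM | run made earlier |  |
| flask | 11 mM | 27.5 mM | 63 µM |  | 6.0 h |

| run | time / h | target / % | uncatalysed product / % |
|---|---|---|---|
| noon | 0.667 | 17.0 | 70.7 |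
| noon | 1.33 | 18.7 | 79.8 |
| noon | 2.00 | 18.9 | 79.7 |
| noon | 3.00 | 19.6 | 81.5 |
| noon | 4.00 | 19.3 | 79.6 |
| midnight | 0.333 | 10.6 | 51.7 |
| midnight | 0.833 | 16.5 | 70.5 |
| midnight | 1.50 | 18.4 | 77.5 |
| midnight | 2.50 | 19.2 | 79.4 |
| midnight | 4.00 | 19.1 | 79.9 |
| summer | 0.250 | 11.8 | 58.8 |
| summer | 0.500 | 16.2 | 75.1 |
| summer | 1.00 | 18.1 | 81.4 |
| summer | 2.00 | 19.0 | 81.4 |
| summer | 4.00 | 18.5 | 81.6 |

(standard deviation of a reading: 0.5 percentage points)

- share of target in target plus uncatalysed product at 40 s
- share of target in target plus uncatalysed product at 15 min
- share of target in target plus uncatalysed product at 6.0 h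
- which of target and uncatalysed product there is more of at 6.0 h

So these last readings showed no clear trend with the charges, but the share did move with time. The summer run showed 16.7% at 0.250 h and 18.5% at 4.00 h.

My first answer was a constant ratio. Pooling the last readings, I got 0.236 of target per unit of uncatalysed product, a selectivity factor. Dividing by the catalyst charged gave 3.75 mM⁻¹, my selectivity per catalyst. No run tested that scaling, since all held 63 µM.

Then I put the ratio back. At 0.250 h the summer run had 58.8% uncatalysed product, so the ratio asked for 13.9% target, but I read 11.8%. So I went round once more. After that reading the summer ratio read 0.294, above the pooled one. In the summer run target lagged at first and gained later, and the pooled ratio holds both stretches.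

For the flask I reckoned 19.1% at 6.0 h, with uncatalysed product ahead. At 15 min I expected about 16.7%, as the summer run read at that time with more reagent, and lower still at 40 s.

The forecast gave 6% (from 1% to 16%), 16.7% (from 15.2% to 18%) and 19.2% (from 18.6% to 19.8%), with uncatalysed product ahead. Its ground for the end share was that “both routes seem to respond alike to substrate and reagent”.

The flask gave 2.07% at 40 s, 16.5% at 15 min and 19.6% at 6.0 h, with uncatalysed product ahead.

    substrate + catalyst ⇌ catalyst + intermediate (K = 0.370, k = 1300 M⁻¹ min⁻¹)
    reagent + catalyst + intermediate → catalyst + target (k = 31000 M⁻² min⁻¹)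
    substrate + reagent → uncatalysed product (k = 2.40 M⁻¹ min⁻¹)

At 6.00 h the flask held 0% of its substrate and 60.0% of its reagent. Its end ratio was 0.244, against 0.236 from the selectivity per catalyst. For the neighbour flask charged with 0.25 mM of catalyst, the same quantity gives a ratio of 0.938, so a share of 48.4%. That neighbour ended at 49.6%.

The data were generated by integration with constants of no real substance; the scatter is artificial.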